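**Retrosynthetic overview**

1. The target is 2-[2-(3-hydroxy-4-methoxyphenyl)ethyl]-6,7-dimethoxychromone: ring A (the 6,7-dimethoxybenzo ring) is fused to ring B (the 4-pyranone), and C2 of ring B carries a CαH2–CβH2 linker to ring C (the 3-hydroxy-4-methoxyphenyl ring).
2. The strategy rests on the Cα–Cβ bond: Cα sits on C2 and is acidified vinylogously through C2=C3 and the C4 carbonyl of ring B, while Cβ is the benzylic carbon of ring C and can be carried as an aldehyde carbon. The bond is cut as Cα=Cβ (retro-hydrogenation, phenol masked as benzyl ether) into 6,7-dimethoxy-2-methylchromone and 3-benzyloxy-4-methoxybenzaldehyde.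
3. The 2-methylchromone goes back to 2-hydroxy-4,5-dimethoxyacetophenone and ethyl acetate (Claisen condensation, then acid cyclodehydration); the aldehyde goes back to isovanillin and benzyl bromide.
4. Ring order: rings A and C are bought, ring B is closed in step 1, the key step closes no ring, and a single hydrogenation then saturates Cα=Cβ and frees the phenol.

Key step: step 3

Remark on the chemistry: the target has no stereocentre; the only stereochemical element that appears on the way, the (E)-alkene of the styrylchromone, is removed in the last step, so no stereocontrol has to be planned.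

**Route**

Step 1
Reactants: 1 2-hydroxy-4,5-dimethoxyacetophenone; 2 ethyl acetate
Product: 4 6,7-dimethoxy-2-methylchromone, via β-diketone 3 (not isolated)
Conditions: NaH (4 equiv), 2 (5 equiv), THF, reflux; then conc. HCl, AcOH, 90 °C
Reagents that add atoms: none
Why: A crossed Claisen condensation of the ketone enolate of the phenoxide with ethyl acetate is driven forward by deprotonation of the β-diketone 3, and acid then brings about the cyclodehydration (phenol oxygen onto the distal carbonyl, loss of water) that closes ring B, the standard entry to 2-methylchromones, under which the aryl methyl ethers are stable.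

Step 2
Reactants: 5 isovanillin (3-hydroxy-4-methoxybenzaldehyde); 6 benzyl bromide
Product: 7 3-benzyloxy-4-methoxybenzaldehyde
Conditions: K2CO3 (1.5 equiv), DMF, 60 °C
Reagents that add atoms: none
Why: Williamson ether synthesis, in which the phenoxide of isovanillin displaces bromide from benzyl bromide by SN2 while the non-enolisable aldehyde is inert to carbonate.

Step 3
Reactants: 4 6,7-dimethoxy-2-methylchromone; 7 3-benzyloxy-4-methoxybenzaldehyde
Product: 9 (E)-2-(3-benzyloxy-4-methoxystyryl)-6,7-dimethoxychromone, via aldol adduct 8 (not isolated)
Conditions: NaOEt (21 wt% in EtOH, 1.5 equiv), abs. EtOH, 0 °C to rt; dil. HCl work-up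
Reagents that add atoms: none
Why: Ethoxide removes a proton from the C2 methyl group of 4 to give a dienolate spread over Cα, C3 and the C4 oxygen, which adds through its exocyclic terminus Cα to aldehyde 7 to give carbinol 8, and E1cB loss of hydroxide then gives the conjugated styryl system; this is a vinylogous aldol (Claisen–Schmidt type) condensation, the established way of joining 2-methylchromones and aryl aldehydes to 2-styrylchromones. No ring is closed in this step, since ring B is in place from step 1 and rings A and C are untouched. The carbinol stereocentre of 8 is transient and is lost on dehydration, so the only stereochemical element formed is the Cα=Cβ geometry, which should be (E) because the reversible E1cB elimination leads to the less hindered conjugated alkene, and it is erased in step 4 in any case. The step needs site selectivity for Cα over C3 and chemoselectivity for methyl deprotonation over conjugate addition of ethoxide at C2, which would open ring B; reaction through Cα is the only pathway that can dehydrate to a product that keeps the pyranone, and adducts at C3 revert. The methoxy groups on ring A, the 7-methoxy group para to the C4 carbonyl in particular, feed electron density into the pyranone and lower the electrophilicity of C2, and a small excess of base at 0 °C to room temperature, together with the expected crystallisation of the sparingly soluble product from ethanol, should keep ring opening in the background. Only the cross-condensation is productive because 7 has no α-hydrogen and 4 offers no carbonyl open to aldol addition, and the benzyl ether is inert to alkoxide.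

Step 4
Reactants: 9 (E)-2-(3-benzyloxy-4-methoxystyryl)-6,7-dimethoxychromone
Product: 10 2-[2-(3-hydroxy-4-methoxyphenyl)ethyl]-6,7-dimethoxychromone
Conditions: H2 (1 atm), 10% Pd/C, THF/MeOH, rt, stopped after uptake of 2 equiv H2
Reagents that add atoms: none
Why: Heterogeneous catalytic hydrogenation should saturate the disubstituted styryl alkene and hydrogenolyse the benzylic C–O bond of the aryl benzyl ether in one operation, while the C2=C3 bond of ring B (a vinylogous ester in a pseudo-aromatic pyranone), the C4 carbonyl and the aryl methyl ethers react far more slowly under these mild conditions; no stereocentre is formed.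

**Compound list**

1 | 2-hydroxy-4,5-dimethoxyacetophenone | COc1cc(O)c(C(C)=O)cc1OC | starting material
2 | ethyl acetate | CCOC(C)=O | starting material
3 | 1-(2-hydroxy-4,5-dimethoxyphenyl)butane-1,3-dione (β-diketone, formed in the flask) | COc1cc(O)c(C(=O)CC(C)=O)cc1OC | intermediate
4 | 6,7-dimethoxy-2-methylchromone (6,7-dimethoxy-2-methyl-4H-chromen-4-one) | COc1cc2oc(C)cc(=O)c2cc1OC | intermediate
5 | isovanillin (3-hydroxy-4-methoxybenzaldehyde) | COc1ccc(C=O)cc1O | starting material
6 | benzyl bromide | BrCc1ccccc1 | starting material
7 | 3-benzyloxy-4-methoxybenzaldehyde | COc1ccc(C=O)cc1OCc1ccccc1 | intermediate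
8 | racemic 2-[2-(3-benzyloxy-4-methoxyphenyl)-2-hydroxyethyl]-6,7-dimethoxychromone (aldol adduct, formed in the flask) | COc1ccc(C(O)Cc2cc(=O)c3cc(OC)c(OC)cc3o2)cc1OCc1ccccc1 | intermediate
9 | (E)-2-(3-benzyloxy-4-methoxystyryl)-6,7-dimethoxychromone | COc1ccc(/C=C/c2cc(=O)c3cc(OC)c(OC)cc3o2)cc1OCc1ccccc1 | intermediate
10 | 2-[2-(3-hydroxy-4-methoxyphenyl)ethyl]-6,7-dimethoxychromone | COc1ccc(CCc2cc(=O)c3cc(OC)c(OC)cc3o2)cc1O | target

**Step count**

Total: 4 steps. Longest linear sequence: 3 steps (step 1 or step 2, then steps 3 and 4).

**Steps most likely to fail**

Step 3 (key condensation). Ethoxide may add at C2 and open ring B faster than the methyl group is deprotonated, or addition to the electron-rich aldehyde may be so slow that base-mediated degradation of the chromone outruns C–C bond formation. The fallback brings in the Cα=Cβ unit already formed and closes ring B around it; it sets out from 7 and 1 and comes back to the route at 9. Aldehyde 7 would be converted by Knoevenagel–Doebner condensation (malonic acid, pyridine, piperidine cat., 90 °C) into (E)-3-(3-benzyloxy-4-methoxyphenyl)acrylic acid F1. Esterification of F1 with phenol 1 (DCC, 4-pyrrolidinopyridine, CH2Cl2, rt) should give 2-acetyl-4,5-dimethoxyphenyl (E)-3-(3-benzyloxy-4-methoxyphenyl)acrylate F2. Baker–Venkataraman acyl transfer (KOH, DMSO, rt) should then give (E)-5-(3-benzyloxy-4-methoxyphenyl)-1-(2-hydroxy-4,5-dimethoxyphenyl)pent-4-ene-1,3-dione F3, and cyclodehydration (p-TsOH cat., DMSO, 90 °C) would deliver 9.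

Step 4 (hydrogenation with debenzylation). Hydrogenation may run on into the C2=C3 bond of ring B before hydrogenolysis of the benzyl ether is complete, or the hydrogenolysis may stall once the alkene is saturated. The fallback separates the two events; it sets out from 9 and comes back at 10. Homogeneous hydrogenation with RhCl(PPh3)3 (cat.), H2 (1 atm), THF/EtOH, 40 °C, which neither cleaves benzyl ethers nor touches the pyranone, should give 2-[2-(3-benzyloxy-4-methoxyphenyl)ethyl]-6,7-dimethoxychromone F4. Lewis-acid debenzylation of F4 (BCl3, pentamethylbenzene as cation scavenger, CH2Cl2, −78 °C) would then free the phenol without loss of the methyl ethers and give 10.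

Step 1 (Claisen condensation and ring closure). Self-condensation of ethyl acetate may consume the ester before the hindered, electron-rich phenoxide enolate is C-acylated, leaving the ketone unconverted. The fallback makes the acyl transfer intramolecular; it sets out from 1 and comes back at 3. Acetylation of 1 (Ac2O, pyridine, DMAP cat., rt) should give 2-acetyl-4,5-dimethoxyphenyl acetate F5, and Baker–Venkataraman rearrangement of F5 (KOtBu, THF, 0 °C to rt) would give β-diketone 3. In this variant 3 is isolated and then closed to 4 with conc. HCl in AcOH as in step 1.

Further compounds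
F1 | step 3 | (E)-3-(3-benzyloxy-4-methoxyphenyl)acrylic acid | COc1ccc(/C=C/C(=O)O)cc1OCc1ccccc1
F2 | step 3 | 2-acetyl-4,5-dimethoxyphenyl (E)-3-(3-benzyloxy-4-methoxyphenyl)acrylate | COc1ccc(/C=C/C(=O)Oc2cc(OC)c(OC)cc2C(C)=O)cc1OCc1ccccc1
F3 | step 3 | (E)-5-(3-benzyloxy-4-methoxyphenyl)-1-(2-hydroxy-4,5-dimethoxyphenyl)pent-4-ene-1,3-dione | COc1ccc(/C=C/C(=O)CC(=O)c2cc(OC)c(OC)cc2O)cc1OCc1ccccc1
F4 | step 4 | 2-[2-(3-benzyloxy-4-methoxyphenyl)ethyl]-6,7-dimethoxychromone | COc1ccc(CCc2cc(=O)c3cc(OC)c(OC)cc3o2)cc1OCc1ccccc1
F5 | step 1 | 2-acetyl-4,5-dimethoxyphenyl acetate | CC(=O)Oc1cc(OC)c(OC)cc1C(C)=O
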